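## Retrosynthetic overview

1. Ring C is closed last: O1–C2 by a catalyst-controlled intramolecular oxa-Michael addition of a 2'-hydroxychalcone (sets C2 = S), followed by one fluoride-mediated global desilylation.
2. The chalcone is not made by aldol condensation: C4–C4a comes from an A-ring aryllithium and a B-ring cinnamoyl Weinreb amide (rings A and B are bought aromatic, as phloroglucinol and 2,4,6-trihydroxybenzaldehyde).
3. Key strategy: the hydrated lavandulyl chain is grown on ring A from a plain prenyl group by Shi epoxidation (creates the centre), SN2 opening at the CH carbon by an allyl nucleophile with inversion (C–C bond and tertiary carbinol at once), and cross-metathesis allyl → prenyl.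
4. Regiochemistry of ring closure (8- not 6-alkyl) is fixed at the outset: O5 is a TIPS ether, while O1 and O7 are MOM ethers that direct the first lithiation between them.
5. Ring order: A (functionalised) → side chain → A + B union → C.

Abbreviations: MOM = CH2OCH3, TIPS = Si(i-Pr)3, TBS = Si(t-Bu)Me2, TMS = SiMe3.

Assumption: reagents that only deliver a small group are listed with SMILES under "Reagents that add atoms" and are not numbered, and both enantiomers of the Shi ketone are taken as commercially available.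

## Route

Step 1
Reactants: 1 phloroglucinol (benzene-1,3,5-triol)
Product: 2 3,5-bis(methoxymethoxy)phenol
Conditions: MOMCl (2.0 equiv), i-Pr2NEt, DMF, 0 °C → rt; chromatographic separation from mono- and tris-ethers
Reagents that add atoms: chloromethyl methyl ether (MOMCl), COCCl
Why: Statistical Williamson-type O-alkylation of two of the three equivalent phenols gives the bis-MOM ether (expect roughly 40–45 %), leaving one oxygen free to be marked as the future O5; no stereocentre.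

Step 2
Reactants: 2 3,5-bis(methoxymethoxy)phenol
Product: 3 [3,5-bis(methoxymethoxy)phenoxy]tri(propan-2-yl)silane
Conditions: TIPSCl, imidazole, DMF, rt
Reagents that add atoms: chlorotri(propan-2-yl)silane (TIPSCl), CC(C)[Si](Cl)(C(C)C)C(C)C
Why: Silylation of the remaining phenol installs a bulky, base-stable, non-directing group that survives every later step and comes off only with fluoride at the end.

Step 3
Reactants: 3 [3,5-bis(methoxymethoxy)phenoxy]tri(propan-2-yl)silane
Product: 5 [3,5-bis(methoxymethoxy)-4-(3-methylbut-2-en-1-yl)phenoxy]tri(propan-2-yl)silane, via aryllithium 4 (not isolated)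
Conditions: n-BuLi (1.1 equiv), THF, 0 °C, 1 h; then CuBr·SMe2 (10 mol %), prenyl bromide, −78 °C → rt
Reagents that add atoms: 1-bromo-3-methylbut-2-ene (prenyl bromide), CC(C)=CCBr
Why: Directed ortho-metalation occurs at the carbon flanked by both OMOM groups (cooperative direction; OTIPS does not direct), and copper-mediated SN2 allylation then gives the linear prenyl arene.

Step 4
Reactants: 5 [3,5-bis(methoxymethoxy)-4-(3-methylbut-2-en-1-yl)phenoxy]tri(propan-2-yl)silane
Product: 6 (4-{[(2S)-3,3-dimethyloxiran-2-yl]methyl}-3,5-bis(methoxymethoxy)phenoxy)tri(propan-2-yl)silane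
Conditions: L-fructose-derived Shi ketone (1,2:4,5-di-O-isopropylidene-β-L-erythro-2,3-hexodiulo-2,6-pyranose, C12H18O6, 30 mol %), Oxone (2KHSO5·KHSO4·K2SO4), K2CO3, Bu4NHSO4, MeCN/CH2(OMe)2/aq. Na2B4O7 buffer (pH 10.5), 0 °C
Reagents that add atoms: potassium peroxymonosulfate (active component of Oxone), [K+].[O-]S(=O)(=O)OO
Why: Shi asymmetric epoxidation, in which the chiral dioxirane transfers oxygen through a spiro transition state to one face of the trisubstituted olefin; the L-fructose-derived ketone gives the (S)-epoxide (the D-fructose-derived one gives R), with ≥ 90 % ee expected for prenyl arenes, and this is the only step that creates the side-chain stereocentre.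

Step 5
Reactants: 6 (4-{[(2S)-3,3-dimethyloxiran-2-yl]methyl}-3,5-bis(methoxymethoxy)phenoxy)tri(propan-2-yl)silane
Product: 7 (2-bromo-4-{[(2S)-3,3-dimethyloxiran-2-yl]methyl}-3,5-bis(methoxymethoxy)phenoxy)tri(propan-2-yl)silane
Conditions: NBS (1.0 equiv), NaHCO3, MeCN, −20 → 0 °C
Reagents that add atoms: N-bromosuccinimide, O=C1CCC(=O)N1Br
Why: Electrophilic aromatic bromination of the very electron-rich ring at one of its two equivalent free positions (between OMOM and OTIPS); it is done at the epoxide stage because no alkene is present, and the neutral buffered conditions leave the epoxide intact.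

Step 6
Reactants: 7 (2-bromo-4-{[(2S)-3,3-dimethyloxiran-2-yl]methyl}-3,5-bis(methoxymethoxy)phenoxy)tri(propan-2-yl)silane
Product: 8 (3R)-3-{[3-bromo-2,6-bis(methoxymethoxy)-4-{[tri(propan-2-yl)silyl]oxy}phenyl]methyl}-2-methylhex-5-en-2-ol
Conditions: allylMgCl (3 equiv), CuBr·SMe2 (15 mol %), THF, −40 → 0 °C; aq. NH4Cl
Reagents that add atoms: allylmagnesium chloride, C=CC[Mg]Cl
Why: Copper-catalysed SN2 opening of the trisubstituted epoxide by the allyl Grignard at the less substituted CH carbon proceeds with inversion (S epoxide → R carbon), forging the C–C bond and unveiling the tertiary alcohol in one step; the low temperature and chloride counter-ion suppress Lewis-acid rearrangement, and the aryl bromide does not exchange with an allyl Grignard.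

Step 7
Reactants: 8 (3R)-3-{[3-bromo-2,6-bis(methoxymethoxy)-4-{[tri(propan-2-yl)silyl]oxy}phenyl]methyl}-2-methylhex-5-en-2-ol
Product: 9 (3R)-3-{[3-bromo-2,6-bis(methoxymethoxy)-4-{[tri(propan-2-yl)silyl]oxy}phenyl]methyl}-2,6-dimethylhept-5-en-2-ol
Conditions: second-generation Grubbs catalyst, RuCl2(=CHPh)(H2IMes)(PCy3) (5 mol %), 2-methylbut-2-ene/CH2Cl2, 40 °C
Reagents that add atoms: 2-methylbut-2-ene, CC=C(C)C
Why: Olefin cross-metathesis with 2-methylbut-2-ene converts the terminal allyl group into the prenyl group with loss of propene; the free tertiary alcohol and aryl bromide are tolerated and the stereocentre is untouched.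

Step 8
Reactants: 10 2,4,6-trihydroxybenzaldehyde
Product: 11 2,4,6-tris{[tert-butyl(dimethyl)silyl]oxy}benzaldehyde
Conditions: TBSCl (3.6 equiv), imidazole, DMF, rt → 40 °C
Reagents that add atoms: tert-butyl(chloro)dimethylsilane (TBSCl), CC(C)(C)[Si](C)(C)Cl
Why: Exhaustive silylation of the phenols gives a B-ring partner whose protecting groups can later be removed with fluoride under near-neutral conditions.

Step 9
Reactants: 11 2,4,6-tris{[tert-butyl(dimethyl)silyl]oxy}benzaldehyde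
Product: 12 (2E)-N-methoxy-N-methyl-3-(2,4,6-tris{[tert-butyl(dimethyl)silyl]oxy}phenyl)prop-2-enamide
Conditions: (EtO)2P(O)CH2C(O)N(OMe)Me, NaH, THF, 0 °C → rt
Reagents that add atoms: diethyl {2-[methoxy(methyl)amino]-2-oxoethyl}phosphonate, CCOP(=O)(CC(=O)N(C)OC)OCC
Why: Horner–Wadsworth–Emmons olefination with the stabilised Weinreb-amide phosphonate gives the E-cinnamoyl Weinreb amide under hydroxide-free conditions that spare the aryl silyl ethers.

Step 10
Reactants: 9 (3R)-3-{[3-bromo-2,6-bis(methoxymethoxy)-4-{[tri(propan-2-yl)silyl]oxy}phenyl]methyl}-2,6-dimethylhept-5-en-2-ol; 12 (2E)-N-methoxy-N-methyl-3-(2,4,6-tris{[tert-butyl(dimethyl)silyl]oxy}phenyl)prop-2-enamide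
Product: 14 (2E)-1-{3-[(2R)-2-(2-hydroxypropan-2-yl)-5-methylhex-4-en-1-yl]-2,4-bis(methoxymethoxy)-6-(TIPS-oxy)phenyl}-3-[2,4,6-tris(TBS-oxy)phenyl]prop-2-en-1-one, via dilithio intermediate 13 (not isolated)
Conditions: t-BuLi (3.1 equiv), THF, −78 °C, 15 min; then 12 (1.2 equiv), −78 → −40 °C; aq. NH4Cl
Reagents that add atoms: none
Why: Weinreb ketone synthesis, in which deprotonation of the tertiary OH and bromine–lithium exchange give an aryllithium that adds once to the Weinreb amide through a stable chelated tetrahedral intermediate; the E-chalcone is delivered directly at −78 °C, cold enough to suppress O→C silyl migration in the ortho-silyloxy aryllithium.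

Step 11
Reactants: 14 (2E)-1-{3-[(2R)-2-(2-hydroxypropan-2-yl)-5-methylhex-4-en-1-yl]-2,4-bis(methoxymethoxy)-6-(TIPS-oxy)phenyl}-3-[2,4,6-tris(TBS-oxy)phenyl]prop-2-en-1-one
Product: 16 (2E)-1-{2,4-dihydroxy-3-[(2R)-2-(2-hydroxypropan-2-yl)-5-methylhex-4-en-1-yl]-6-(TIPS-oxy)phenyl}-3-[2,4,6-tris(TBS-oxy)phenyl]prop-2-en-1-one, via tris-TMS ether 15 (not isolated)
Conditions: TMSOTf (6 equiv), 2,2'-bipyridyl (9 equiv), CH2Cl2, 0 °C → rt; then H2O/THF (citric acid, pH ≈ 4), rt
Reagents that add atoms: none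
Why: TMSOTf/2,2'-bipyridyl chemoselectively converts aryl MOM ethers into aryl TMS ethers (the methoxymethyl group leaves on bipyridyl) under buffered, non-protic conditions that tolerate the TIPS/TBS aryl ethers, the alkene and the tertiary alcohol and avoid a protic acid that would cyclise the chalcone racemically; water then hydrolyses the labile TMS ethers.

Step 12
Reactants: 16 (2E)-1-{2,4-dihydroxy-3-[(2R)-2-(2-hydroxypropan-2-yl)-5-methylhex-4-en-1-yl]-6-(TIPS-oxy)phenyl}-3-[2,4,6-tris(TBS-oxy)phenyl]prop-2-en-1-one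
Product: 17 (2E)-1-{4-(TBS-oxy)-2-hydroxy-3-[(2R)-2-(2-hydroxypropan-2-yl)-5-methylhex-4-en-1-yl]-6-(TIPS-oxy)phenyl}-3-[2,4,6-tris(TBS-oxy)phenyl]prop-2-en-1-one
Conditions: TBSCl (1.1 equiv), imidazole, CH2Cl2, 0 °C
Reagents that add atoms: tert-butyl(chloro)dimethylsilane (TBSCl), CC(C)(C)[Si](C)(C)Cl
Why: Chemoselective silylation of the 4'-OH, the more acidic, non-chelated phenol; the 2'-OH is hydrogen-bonded to the ketone and flanked by two substituents and the tertiary alcohol is inert to TBSCl/imidazole, so only the future O1 remains free.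

Step 13
Reactants: 17 (2E)-1-{4-(TBS-oxy)-2-hydroxy-3-[(2R)-2-(2-hydroxypropan-2-yl)-5-methylhex-4-en-1-yl]-6-(TIPS-oxy)phenyl}-3-[2,4,6-tris(TBS-oxy)phenyl]prop-2-en-1-one
Product: 18 (2S)-7-(TBS-oxy)-8-[(2R)-2-(2-hydroxypropan-2-yl)-5-methylhex-4-en-1-yl]-5-(TIPS-oxy)-2-[2,4,6-tris(TBS-oxy)phenyl]-2,3-dihydro-4H-chromen-4-one
Conditions: quinidine-derived bifunctional thiourea N-[3,5-bis(trifluoromethyl)phenyl]-N'-(9-deoxy-epi-quinidin-9-yl)thiourea (C29H28F6N4OS, 15 mol %), 4 Å molecular sieves, toluene, 0 °C → rt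
Reagents that add atoms: none
Why: Proposed new method: 6-endo intramolecular oxa-Michael addition under bifunctional catalysis, in which the quinuclidine nitrogen deprotonates the single free 2'-phenol while the thiourea hydrogen-bonds the enone carbonyl, so the phenoxide is delivered to one face of the β-carbon and C2 is set as S by the catalyst (the remote side-chain centre exerts no control); the quinine-derived pseudo-enantiomer gives 2R and the sense is confirmed by CD before scale-up; the closest known reactions are the cinchona-alkaloid-catalysed cyclisation of 2'-hydroxychalcones (moderate ee) and the thiourea-catalysed asymmetric flavanone synthesis from β-ketoester-activated chalcones (high ee).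

Step 14
Reactants: 18 (2S)-7-(TBS-oxy)-8-[(2R)-2-(2-hydroxypropan-2-yl)-5-methylhex-4-en-1-yl]-5-(TIPS-oxy)-2-[2,4,6-tris(TBS-oxy)phenyl]-2,3-dihydro-4H-chromen-4-one
Product: 19 (2S)-5,7-dihydroxy-8-[(2R)-2-(2-hydroxypropan-2-yl)-5-methylhex-4-en-1-yl]-2-(2,4,6-trihydroxyphenyl)-2,3-dihydro-4H-chromen-4-one
Conditions: HF·pyridine, pyridine, THF, 0 °C → rt
Reagents that add atoms: none
Why: Fluoride-mediated cleavage of all five aryl silyl ethers (Si–F bond formation) under buffered, slightly acidic conditions, avoiding both the base that would open the flavanone to the chalcone and the strong acid that would ionise C2 or the tertiary carbinol, so both stereocentres and the prenyl alkene survive.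

## Compound list

1 | phloroglucinol (benzene-1,3,5-triol) | Oc1cc(O)cc(O)c1 | starting material
2 | 3,5-bis(methoxymethoxy)phenol | COCOc1cc(O)cc(OCOC)c1 | intermediate
3 | [3,5-bis(methoxymethoxy)phenoxy]tri(propan-2-yl)silane | COCOc1cc(OCOC)cc(O[Si](C(C)C)(C(C)C)C(C)C)c1 | intermediate
4 | [2,6-bis(methoxymethoxy)-4-{[tri(propan-2-yl)silyl]oxy}phenyl]lithium (not isolated) | [Li]c1c(OCOC)cc(O[Si](C(C)C)(C(C)C)C(C)C)cc1OCOC | intermediate
5 | [3,5-bis(methoxymethoxy)-4-(3-methylbut-2-en-1-yl)phenoxy]tri(propan-2-yl)silane | CC(C)=CCc1c(OCOC)cc(O[Si](C(C)C)(C(C)C)C(C)C)cc1OCOC | intermediate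
6 | (4-{[(2S)-3,3-dimethyloxiran-2-yl]methyl}-3,5-bis(methoxymethoxy)phenoxy)tri(propan-2-yl)silane | CC1(C)O[C@H]1Cc2c(OCOC)cc(O[Si](C(C)C)(C(C)C)C(C)C)cc2OCOC | intermediate
7 | (2-bromo-4-{[(2S)-3,3-dimethyloxiran-2-yl]methyl}-3,5-bis(methoxymethoxy)phenoxy)tri(propan-2-yl)silane | CC1(C)O[C@H]1Cc2c(OCOC)cc(O[Si](C(C)C)(C(C)C)C(C)C)c(Br)c2OCOC | intermediate
8 | (3R)-3-{[3-bromo-2,6-bis(methoxymethoxy)-4-{[tri(propan-2-yl)silyl]oxy}phenyl]methyl}-2-methylhex-5-en-2-ol | C=CC[C@H](Cc1c(OCOC)cc(O[Si](C(C)C)(C(C)C)C(C)C)c(Br)c1OCOC)C(C)(C)O | intermediate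
9 | (3R)-3-{[3-bromo-2,6-bis(methoxymethoxy)-4-{[tri(propan-2-yl)silyl]oxy}phenyl]methyl}-2,6-dimethylhept-5-en-2-ol | CC(C)=CC[C@H](Cc1c(OCOC)cc(O[Si](C(C)C)(C(C)C)C(C)C)c(Br)c1OCOC)C(C)(C)O | intermediate
10 | 2,4,6-trihydroxybenzaldehyde | O=Cc1c(O)cc(O)cc1O | starting material
11 | 2,4,6-tris{[tert-butyl(dimethyl)silyl]oxy}benzaldehyde | O=Cc1c(O[Si](C)(C)C(C)(C)C)cc(O[Si](C)(C)C(C)(C)C)cc1O[Si](C)(C)C(C)(C)C | intermediate
12 | (2E)-N-methoxy-N-methyl-3-(2,4,6-tris{[tert-butyl(dimethyl)silyl]oxy}phenyl)prop-2-enamide | CON(C)C(=O)/C=C/c1c(O[Si](C)(C)C(C)(C)C)cc(O[Si](C)(C)C(C)(C)C)cc1O[Si](C)(C)C(C)(C)C | intermediate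
13 | dilithio derivative of 9: aryllithium at the former C–Br carbon and lithium tertiary alkoxide (not isolated) | CC(C)=CC[C@H](Cc1c(OCOC)cc(O[Si](C(C)C)(C(C)C)C(C)C)c([Li])c1OCOC)C(C)(C)O[Li] | intermediate
14 | (2E)-1-{3-[(2R)-2-(2-hydroxypropan-2-yl)-5-methylhex-4-en-1-yl]-2,4-bis(methoxymethoxy)-6-{[tri(propan-2-yl)silyl]oxy}phenyl}-3-(2,4,6-tris{[tert-butyl(dimethyl)silyl]oxy}phenyl)prop-2-en-1-one | CC(C)=CC[C@H](Cc1c(OCOC)cc(O[Si](C(C)C)(C(C)C)C(C)C)c(C(=O)/C=C/c2c(O[Si](C)(C)C(C)(C)C)cc(O[Si](C)(C)C(C)(C)C)cc2O[Si](C)(C)C(C)(C)C)c1OCOC)C(C)(C)O | intermediate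
15 | tris-TMS ether of 16: 2'-O, 4'-O and tertiary O as trimethylsilyl ethers (not isolated) | CC(C)=CC[C@H](Cc1c(O[Si](C)(C)C)cc(O[Si](C(C)C)(C(C)C)C(C)C)c(C(=O)/C=C/c2c(O[Si](C)(C)C(C)(C)C)cc(O[Si](C)(C)C(C)(C)C)cc2O[Si](C)(C)C(C)(C)C)c1O[Si](C)(C)C)C(C)(C)O[Si](C)(C)C | intermediate
16 | (2E)-1-{2,4-dihydroxy-3-[(2R)-2-(2-hydroxypropan-2-yl)-5-methylhex-4-en-1-yl]-6-{[tri(propan-2-yl)silyl]oxy}phenyl}-3-(2,4,6-tris{[tert-butyl(dimethyl)silyl]oxy}phenyl)prop-2-en-1-one | CC(C)=CC[C@H](Cc1c(O)cc(O[Si](C(C)C)(C(C)C)C(C)C)c(C(=O)/C=C/c2c(O[Si](C)(C)C(C)(C)C)cc(O[Si](C)(C)C(C)(C)C)cc2O[Si](C)(C)C(C)(C)C)c1O)C(C)(C)O | intermediate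
17 | (2E)-1-{4-{[tert-butyl(dimethyl)silyl]oxy}-2-hydroxy-3-[(2R)-2-(2-hydroxypropan-2-yl)-5-methylhex-4-en-1-yl]-6-{[tri(propan-2-yl)silyl]oxy}phenyl}-3-(2,4,6-tris{[tert-butyl(dimethyl)silyl]oxy}phenyl)prop-2-en-1-one | CC(C)=CC[C@H](Cc1c(O[Si](C)(C)C(C)(C)C)cc(O[Si](C(C)C)(C(C)C)C(C)C)c(C(=O)/C=C/c2c(O[Si](C)(C)C(C)(C)C)cc(O[Si](C)(C)C(C)(C)C)cc2O[Si](C)(C)C(C)(C)C)c1O)C(C)(C)O | intermediate
18 | (2S)-7-{[tert-butyl(dimethyl)silyl]oxy}-8-[(2R)-2-(2-hydroxypropan-2-yl)-5-methylhex-4-en-1-yl]-5-{[tri(propan-2-yl)silyl]oxy}-2-(2,4,6-tris{[tert-butyl(dimethyl)silyl]oxy}phenyl)-2,3-dihydro-4H-chromen-4-one | CC(C)=CC[C@H](Cc1c(O[Si](C)(C)C(C)(C)C)cc(O[Si](C(C)C)(C(C)C)C(C)C)c2c1O[C@H](c1c(O[Si](C)(C)C(C)(C)C)cc(O[Si](C)(C)C(C)(C)C)cc1O[Si](C)(C)C(C)(C)C)CC2=O)C(C)(C)O | intermediate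
19 | (2S)-5,7-dihydroxy-8-[(2R)-2-(2-hydroxypropan-2-yl)-5-methylhex-4-en-1-yl]-2-(2,4,6-trihydroxyphenyl)-2,3-dihydro-4H-chromen-4-one | CC(C)=CC[C@H](Cc1c(O)cc(O)c2c1O[C@H](c1c(O)cc(O)cc1O)CC2=O)C(C)(C)O | target

## Step count and risks

Total step count: 14. Longest linear sequence: 12 (steps 1–7 and 10–14); steps 8–9 make the B-ring partner.

Three steps most likely to fail:

Step 13 (stereoselective ring closure). The chalcone is unactivated, electron-rich and flanked by bulky ortho groups, so the catalysed oxa-Michael addition may be slow or poorly selective. The fallback sets out from 17 and comes back at 18. Compound 17 is cyclised without stereocontrol (catalytic DBU, dry CH2Cl2) to the 2-epimeric silylated flavanone mixture F1. F1 is then resolved kinetically by asymmetric transfer hydrogenation with RuCl[(R,R)-TsDPEN](p-cymene), a divalent ruthenium catalyst, in HCO2H/Et3N, stopped near 50 % conversion. The (R,R)-catalyst delivers hydride trans to the 2-aryl group to give the 4R alcohol, so the (2R)-epimer is consumed as the cis-(2R,4R)-flavan-4-ol F2 and the (2S)-ketone 18 is recovered by chromatography. F2 can be returned to the pool by Dess–Martin oxidation and DBU equilibration back to F1.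

Step 6 (epoxide opening at a hindered secondary carbon). Magnesium-halide-induced rearrangement to a ketone or attack at the tertiary carbon may compete. The fallback sets out from 3 (through its lithio derivative 4) and comes back at 9, replacing steps 3–7 by an auxiliary-controlled alkylation. Compound 4 is transmetalated to the arylcopper (CuBr·SMe2, Me3SiCl) and added in conjugate fashion to (4R)-3-acryloyl-4-benzyl-1,3-oxazolidin-2-one to give the 3-arylpropanoyl imide F3. The ring is brominated with NBS to the bromo imide F4. The sodium Z-enolate (NaN(SiMe3)2, THF, −78 °C) is alkylated with prenyl bromide anti to the benzyl group (Evans alkylation, sets the centre R) to give the prenylated imide F5. MeOMgBr exchanges the auxiliary for a methyl ester, giving the methyl ester F6. Double addition of MeMgBr/CeCl3 then gives 9.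

Step 10 (hindered aryllithium next to OTIPS; possible silyl migration or poor acylation). The fallback sets out from 9 and 11 and comes back at 14, avoiding any organolithium on ring A. Boron-Wittig olefination of 11 with bis(pinacolato)borylmethane and lithium 2,2,6,6-tetramethylpiperidide gives the E-alkenylboronate F7. A palladium-catalysed carbonylative Suzuki–Miyaura coupling of 9, CO (1 atm) and F7 (palladium diacetate, di(1-adamantyl)-n-butylphosphine, K3PO4, anhydrous toluene, 80 °C) then gives the aryl vinyl ketone 14.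

Further compounds
F1 | step 13 | 2-epimeric mixture (2RS) of 18 | CC(C)=CC[C@H](Cc1c(O[Si](C)(C)C(C)(C)C)cc(O[Si](C(C)C)(C(C)C)C(C)C)c2c1OC(c1c(O[Si](C)(C)C(C)(C)C)cc(O[Si](C)(C)C(C)(C)C)cc1O[Si](C)(C)C(C)(C)C)CC2=O)C(C)(C)O
F2 | step 13 | (2R,4R)-7-(TBS-oxy)-8-[(2R)-2-(2-hydroxypropan-2-yl)-5-methylhex-4-en-1-yl]-5-(TIPS-oxy)-2-[2,4,6-tris(TBS-oxy)phenyl]-3,4-dihydro-2H-chromen-4-ol | CC(C)=CC[C@H](Cc1c(O[Si](C)(C)C(C)(C)C)cc(O[Si](C(C)C)(C(C)C)C(C)C)c2c1O[C@@H](c1c(O[Si](C)(C)C(C)(C)C)cc(O[Si](C)(C)C(C)(C)C)cc1O[Si](C)(C)C(C)(C)C)C[C@H]2O)C(C)(C)O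
F3 | step 6 | (4R)-4-benzyl-3-{3-[2,6-bis(methoxymethoxy)-4-{[tri(propan-2-yl)silyl]oxy}phenyl]propanoyl}-1,3-oxazolidin-2-one | O=C(CCc1c(OCOC)cc(O[Si](C(C)C)(C(C)C)C(C)C)cc1OCOC)N1[C@H](Cc2ccccc2)COC1=O
F4 | step 6 | (4R)-4-benzyl-3-{3-[3-bromo-2,6-bis(methoxymethoxy)-4-{[tri(propan-2-yl)silyl]oxy}phenyl]propanoyl}-1,3-oxazolidin-2-one | O=C(CCc1c(OCOC)cc(O[Si](C(C)C)(C(C)C)C(C)C)c(Br)c1OCOC)N1[C@H](Cc2ccccc2)COC1=O
F5 | step 6 | (4R)-4-benzyl-3-[(2R)-2-{[3-bromo-2,6-bis(methoxymethoxy)-4-{[tri(propan-2-yl)silyl]oxy}phenyl]methyl}-5-methylhex-4-enoyl]-1,3-oxazolidin-2-one | CC(C)=CC[C@H](Cc1c(OCOC)cc(O[Si](C(C)C)(C(C)C)C(C)C)c(Br)c1OCOC)C(=O)N1[C@H](Cc2ccccc2)COC1=O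
F6 | step 6 | methyl (2R)-2-{[3-bromo-2,6-bis(methoxymethoxy)-4-{[tri(propan-2-yl)silyl]oxy}phenyl]methyl}-5-methylhex-4-enoate | CC(C)=CC[C@H](Cc1c(OCOC)cc(O[Si](C(C)C)(C(C)C)C(C)C)c(Br)c1OCOC)C(=O)OC
F7 | step 10 | 4,4,5,5-tetramethyl-2-[(E)-2-(2,4,6-tris{[tert-butyl(dimethyl)silyl]oxy}phenyl)ethenyl]-1,3,2-dioxaborolane | CC1(C)OB(/C=C/c2c(O[Si](C)(C)C(C)(C)C)cc(O[Si](C)(C)C(C)(C)C)cc2O[Si](C)(C)C(C)(C)C)OC1(C)C
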